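## The problem

Target **30** is an all-trans 1-aryltetralin of configuration (1S,2R,3R). In tetralin numbering C1 carries the 4-hydroxy-3,5-dimethoxyphenyl group, C2 and C3 carry the hydroxymethyl carbons C9' and C9, C4 is a methylene, and ring A (C4a to C8a) bears methoxy groups at C6 and C8 and a hydroxyl group at C7. Ring B is joined to this pentasubstituted benzene by two adjacent carbon–carbon bonds, C4–C4a and C1–C8a, whose ring A ends differ sharply: C8a is ortho and para to methoxy groups, whereas C4a is meta to both and para only to the twisted central oxygen, so electrophilic substitution can close a ring at C8a but hardly at C4a. C2 and C3 are a trans pair of CH–CH2O units that no later centre can correct, so they have to be set early and in absolute terms. C1 is doubly benzylic, ionisable and crowded by the peri methoxy group at C8; it can be set last under the influence of C2, but because the peri interaction pushes the C1 aryl group out of the ring plane, the 1,2-trans arrangement cannot be assumed to be the thermodynamic one and has to be fixed kinetically. The two hindered phenols, which are prone to quinone methide formation, and the two primary alcohols must stay masked through carbanion, fluoride and acid chemistry, and any intermediate with oxygen β to a carbonyl group can lose alkoxide. The enabling feature is the ortho relationship of C4a and C8a next to the C8 methoxy group: a 3-alkoxyaryne takes a carbon nucleophile at the remote carbon and leaves a carbanion beside oxygen. If that nucleophile and the electrophile that follows are C4 and C1 of a four-membered ketone already holding C2 and C3, both ring A bonds and ring B arise in one operation.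

## Retrosynthesis

**Protecting groups (30 ⇐ 29).** No skeletal bond is cut. All four hydroxyl groups are carried as benzyl ethers in **29** and released together by hydrogenolysis. Benzyl ethers tolerate every reagent class the route uses (enolates, fluoride, organocerium, Mg in MeOH, acid and silane), so one protecting group serves throughout.

**C1: the C1–H and C1–aryl bonds (29 ⇐ 28 ⇐ 27 ⇐ 22 + 24).** The C1–H bond is cut first, back to the tertiary diaryl carbinol **28**, whose cation takes up hydride. Then the C1–aryl bond is cut, back to ketone **22** and the organocerium reagent **26** made from bromide **24** (one benzylation from phenol **23**). The sulfone left by the key step is removed between the two events (**27** → **28**), when no ketone is present to compete for the reductant. The neighbouring option, arylating a secondary C1 cation with a phenol, is shorter by one building block. However, a nucleophile entering a half-chair benzylic cation is expected to arrive axially, on the face of the pseudo-equatorial C2 arm, and for the 1,2-trans target that face must receive hydrogen, not the aryl group. The forward sequence must add an aryl nucleophile to a hindered, enolisable ketone and then deliver hydride with facial control from C2.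

**Ring B: the C4–C4a and C1–C8a bonds (22 ⇐ 9 + 19).** Both bonds between ring A and ring B are cut at once, giving the aryne precursor **9** and the sulfonyl cyclobutanone **19**. This cut is preferred over a Friedel–Crafts closure because C4–C4a is formed by nucleophilic attack on an aryne, exactly at the position where electrophilic substitution is weakest, while C8a is the position where the methoxy group places the aryl anion. The precursors are a single benzene ring and a four-membered ring holding the complete C1–C4 chain with the trans C2/C3 pair. The forward reaction requires carbanion addition to the aryne, closure of the aryl anion onto the cyclobutanone carbonyl and fragmentation, with the sulfone dictating which bond breaks.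

**The activating group (19 ⇐ 18 ⇐ 17).** The C4–S bond is cut. The sulfone is introduced as a sulfide at the only α-methylene of cyclobutanone **17** and oxidised. A sulfone is chosen over an ester because it acidifies C4 enough for fluoride, stabilises the carbanion released in the fragmentation and can be removed reductively from a benzylic position.

**The cyclobutane (17 ⇐ 16 ⇐ 15 ⇐ 14 ⇐ 12 + 13; 12 ⇐ 10 + 11).** The two ring bonds on either side of the ketal carbon and its methylene neighbour (ketal carbon–C2 and C4–C3) are cut, giving fumarate **12** and ketene acetal **13**. The (E)-alkene supplies the trans relationship and the menthyl auxiliary supplies the absolute configuration. Ester reduction, benzylation and ketal hydrolysis (**14** → **15** → **16** → **17**) are functional-group changes only. **12** comes from fumaric acid **10** and two equivalents of (+)-menthol **11**. This auxiliary-controlled [2+2] is preferred over an auxiliary-bearing keteniminium cycloaddition because its facial control is far better established.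

**The aryne precursor (9 ⇐ 5 ⇐ 4 ⇐ 2 ⇐ 1).** The C–Si and O–S bonds are cut back to bromophenol **5**, the C–Br bond back to phenol **4**, and the phenol oxygen back to the aldehyde carbon of **2**, the benzyl ether of syringaldehyde **1**. Syringaldehyde already differentiates the central oxygen from the two methoxy groups, and the symmetry of **4** makes the bromination regiochemically unambiguous.

## Roads not taken

Alternative 1: The cut removes both hydroxymethyl carbons at once (C2–C9' and C3–C9). In the forward direction dichloroketene A3 adds across the C2=C3 double bond of the 1-aryl-1,4-dihydronaphthalene A2, anti to the aryl group, to give the cis-fused dichlorocyclobutanone A1.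
- Merits: the cycloaddition is a robust, well-known reaction on cis-disubstituted alkenes, it brings in both missing carbons, and C1 controls the face. On precedent this key step is clearly stronger than the aryne insertion.
- Weak points: A1 is cis-fused, so C2 and C3 come out cis while the target is trans. The four-membered ring must be cleaved between C9 and C9', the dichloromethyl carbon converted to an alcohol and one centre epimerised, about four further operations. A2 is a doubly benzylic skipped diene that isomerises into conjugation or aromatises easily. Its C1 centre, the only source of absolute configuration, must first be made by an asymmetric arylation of a di-ortho-substituted ring.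
- Comparison: the chosen plan offsets its weaker precedent by delivering the trans C2/C3 pair directly from a reliable auxiliary-controlled cycloaddition, with no epimerisation, and by keeping the ionisable C1 centre until the end.

Alternative 2: The cut is the C2–C3 bond. The open-chain diester A5, in which C1 already bears both aryl groups, is doubly deprotonated with LiN(iPr)2 and the bis-enolate is oxidised by CuCl2 so that the two α-carbons couple, giving the all-trans diester A4.
- Merits: ring B and two stereocentres form in one step, every reaction type is known, and A4 needs only ester reduction and hydrogenolysis, so the primary alcohols are never protected. In endgame length this road is better than the chosen one.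
- Weak points: A5 requires an enantioselective conjugate arylation with a di-ortho-substituted aryl group. C1 alone must then steer two new centres. Equilibration through the ester enolates is possible, but with the peri methoxy group the all-trans isomer is not clearly the most stable. The electron-rich rings and the doubly benzylic C1–H are exposed to the oxidant, and intermolecular coupling and Dieckmann condensation compete.
- Comparison: the chosen plan offers absolute control of C2/C3 and has no oxidative step on electron-rich arenes. It pays with benzyl protection and a longer sequence after the key step.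

Alternative 3: The cut is C4–C4a, made by electrophilic substitution. The aroyl cyclopropane lactone A7, assembled in a short known cyclopropanation–lactonisation sequence from (R)-epichlorohydrin A8, is treated with a Lewis acid so that C4a attacks the cyclopropane methylene C4 with cleavage of C2–C4, closing ring B as the lactone-fused tetralone A6.
- Merits: the chirality comes from a cheap building block, C9 and C9' are differentiated as lactone carbons, and the route to the tetralone is the shortest of all. In both respects it is better than the chosen plan.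
- Weak points: it forms the same C4–C4a bond as the chosen plan, but at the least nucleophilic ring position (meta to both methoxy groups and ortho to the acyl group), with an acceptor-only cyclopropane that must open at its unsubstituted carbon. A6 is a strongly enolised β-keto lactone, which makes aryl addition to C1 difficult, and C1 and C2 must then both be set from C3 alone.
- Comparison: the chosen plan makes this bond by carbanion attack on an aryne, where the ring electronics help, and arrives with the trans C2/C3 pair already fixed.

Key step: step 12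

Assumption: the Et2AlCl-promoted [2+2] of a dimenthyl fumarate is taken to follow its established facial sense, the (−)-menthyl ester giving the (1S,2R) cycloadduct, so the (+)-menthyl ester is used to reach the (1R,2S) series that maps onto C3 and C2 of the target.

## Route

**Step 1**
Reactants: 1 syringaldehyde (4-hydroxy-3,5-dimethoxybenzaldehyde)
Product: 2 4-(benzyloxy)-3,5-dimethoxybenzaldehyde
Conditions: BnBr, K2CO3, DMF, 60 °C
Reagents that add atoms: benzyl bromide, BrCc1ccccc1
Why: Williamson O-benzylation of the acidic phenol; the aldehyde is inert to carbonate in DMF.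

**Step 2**
Reactants: 2 4-(benzyloxy)-3,5-dimethoxybenzaldehyde
Product: 4 4-(benzyloxy)-3,5-dimethoxyphenol, via aryl formate 3 (not isolated)
Conditions: mCPBA, CH2Cl2, 0 °C to rt; then K2CO3, MeOH, rt
Reagents that add atoms: mCPBA, O=C(OO)c1cccc(Cl)c1
Why: Dakin-type Baeyer–Villiger oxidation in which the electron-rich aryl group migrates to give formate 3, followed by carbonate-mediated methanolysis; the ether groups are untouched.

**Step 3**
Reactants: 4 4-(benzyloxy)-3,5-dimethoxyphenol
Product: 5 4-(benzyloxy)-2-bromo-3,5-dimethoxyphenol
Conditions: NBS (1.0 equiv), CH2Cl2, −78 to 0 °C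
Reagents that add atoms: N-bromosuccinimide, O=C1CCC(=O)N1Br
Why: Electrophilic aromatic bromination ortho to the free hydroxyl; the two open positions are equivalent, so only over-bromination has to be held back by stoichiometry and low temperature.

**Step 4**
Reactants: 5 4-(benzyloxy)-2-bromo-3,5-dimethoxyphenol
Product: 9 4-(benzyloxy)-3,5-dimethoxy-2-(trimethylsilyl)phenyl trifluoromethanesulfonate, via aryl silyl ether 6 (not isolated), via aryllithium 7 (not isolated), via lithium silylphenoxide 8 (not isolated)
Conditions: HN(SiMe3)2, THF, reflux, then evaporation; n-BuLi, THF, −100 to −78 °C; Tf2O, −100 °C to rt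
Reagents that add atoms: hexamethyldisilazane, C[Si](C)(C)N[Si](C)(C)C; trifluoromethanesulfonic anhydride, O=S(=O)(OS(=O)(=O)C(F)(F)F)C(F)(F)F
Why: O-silylation, bromine–lithium exchange and retro-Brook 1,3-shift of silicon from oxygen to carbon give phenoxide 8, which is triflated in the same flask; this is the standard entry to 2-(trimethylsilyl)aryl triflates and the benzyl ether survives n-BuLi at this temperature.

**Step 5**
Reactants: 10 fumaric acid; 11 (+)-menthol, (1S,2R,5S)-5-methyl-2-(propan-2-yl)cyclohexan-1-ol
Product: 12 di-(+)-menthyl fumarate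
Conditions: 11 (2.2 equiv in all), TsOH·H2O (cat.), toluene, reflux, Dean–Stark trap
Reagents that add atoms: (+)-menthol (second equivalent of 11), C[C@H]1CC[C@@H]([C@H](C1)O)C(C)C
Why: Twofold Fischer esterification with azeotropic removal of water, each carboxyl group taking up one molecule of 11; the (E)-geometry is the stable one and the menthol stereocentres are not touched.

**Step 6**
Reactants: 12 di-(+)-menthyl fumarate; 13 1,1-dimethoxyethene
Product: 14 di-(+)-menthyl (1R,2S)-3,3-dimethoxycyclobutane-1,2-dicarboxylate
Conditions: Et2AlCl (2 equiv), toluene, −78 °C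
Reagents that add atoms: none
Why: Lewis-acid-promoted stepwise [2+2] cycloaddition (Michael addition of the ketene acetal, then ring closure of the zwitterion) in which the Et2AlCl-complexed menthyl esters shield one face of the fumarate; both ring stereocentres (the future C3 and C2) are set here by the auxiliary and their trans relation comes from the (E)-alkene.

**Step 7**
Reactants: 14 di-(+)-menthyl (1R,2S)-3,3-dimethoxycyclobutane-1,2-dicarboxylate
Product: 15 [(1R,2R)-3,3-dimethoxycyclobutane-1,2-diyl]dimethanol
Conditions: LiAlH4, THF, 0 °C to rt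
Reagents that add atoms: none
Why: LiAlH4 reduction of both esters releases the auxiliary for recovery; the ketal is inert and the change of one descriptor is only a change of CIP priorities.

**Step 8**
Reactants: 15 [(1R,2R)-3,3-dimethoxycyclobutane-1,2-diyl]dimethanol
Product: 16 (2R,3R)-2,3-bis[(benzyloxy)methyl]-1,1-dimethoxycyclobutane
Conditions: NaH (2.4 equiv), BnBr (2.4 equiv), Bu4NI (cat.), THF/DMF, 0 °C to rt
Reagents that add atoms: benzyl bromide, BrCc1ccccc1; benzyl bromide (second equivalent), BrCc1ccccc1
Why: Williamson etherification of both primary alkoxides, one benzyl group on each, while the ketal keeps the ring carbonyl masked from base.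

**Step 9**
Reactants: 16 (2R,3R)-2,3-bis[(benzyloxy)methyl]-1,1-dimethoxycyclobutane
Product: 17 (2R,3R)-2,3-bis[(benzyloxy)methyl]cyclobutan-1-one
Conditions: aq. H2SO4 (0.5 M), MeCN, rt
Reagents that add atoms: water, O
Why: Acid-catalysed ketal hydrolysis; the benzyl ethers are stable and the trans arrangement at the now enolisable C2 is the thermodynamically preferred one.

**Step 10**
Reactants: 17 (2R,3R)-2,3-bis[(benzyloxy)methyl]cyclobutan-1-one
Product: 18 (2R,3R)-2,3-bis[(benzyloxy)methyl]-4-(phenylsulfanyl)cyclobutan-1-one (C4 epimers)
Conditions: LiN(SiMe3)2, THF, −78 °C; PhSO2SPh, −78 °C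
Reagents that add atoms: S-phenyl benzenethiosulfonate, O=S(=O)(Sc1ccccc1)c1ccccc1
Why: Kinetic deprotonation at the unsubstituted α-methylene (C4) rather than at the more hindered C2, whose enolate could expel benzyloxide, and α-sulfenylation of the lithium enolate with a thiosulfonate; the C4 configuration is irrelevant.

**Step 11**
Reactants: 18 (2R,3R)-2,3-bis[(benzyloxy)methyl]-4-(phenylsulfanyl)cyclobutan-1-one
Product: 19 (2R,3R)-2,3-bis[(benzyloxy)methyl]-4-(phenylsulfonyl)cyclobutan-1-one (C4 epimers)
Conditions: nPr4N[RuO4] (cat.), NMO (3 equiv), 4 Å MS, MeCN, rt to 40 °C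
Reagents that add atoms: N-methylmorpholine N-oxide, C[N+]1([O-])CCOCC1; N-methylmorpholine N-oxide (second equivalent), C[N+]1([O-])CCOCC1
Why: Oxidation of the sulfide to the sulfone catalysed by nPr4N[RuO4] with the amine oxide as terminal oxidant, one oxygen atom from each of two equivalents; a non-peracid oxidant is chosen because a peracid could ring-expand the cyclobutanone by Baeyer–Villiger oxidation.

**Step 12**
Reactants: 9 4-(benzyloxy)-3,5-dimethoxy-2-(trimethylsilyl)phenyl trifluoromethanesulfonate; 19 (2R,3R)-2,3-bis[(benzyloxy)methyl]-4-(phenylsulfonyl)cyclobutan-1-one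
Product: 22 (2R,3R)-7-(benzyloxy)-2,3-bis[(benzyloxy)methyl]-6,8-dimethoxy-4-(phenylsulfonyl)-3,4-dihydronaphthalen-1(2H)-one (C4 epimers), via aryne 20 (not isolated), via fused cesium alkoxide 21 (not isolated)
Conditions: 9 (1.3 equiv), anhydrous CsF (3 equiv), MeCN, 25 to 60 °C
Reagents that add atoms: none
Why: Proposed new method: fluoride removes the silyl group of 9 with loss of triflate to give aryne 20 and also deprotonates 19 at C4, between carbonyl and sulfone; the closest known reaction type is the acyl-alkylation of arynes by β-keto esters and β-keto sulfones (formal insertion into the C–C σ-bond), used for two-carbon ring expansion of five- to seven-membered substrates but not of a cyclobutanone. The carbanion attacks the aryne carbon remote from the C8 methoxy group (future C4a), since the alkoxy group distorts the aryne so that this carbon is the electrophilic one and the charge develops at C8a beside the inductively withdrawing oxygen; this carbon is also the unhindered one. The C8a anion then adds to the neighbouring ketone (4-exo-trig) to give the benzocyclobutenoxide 21. Retro-aldol-type fragmentation of the original C1–C4 bond opens both four-membered rings and leaves a sulfone- and aryl-stabilised carbanion, so ring B is formed by two-carbon ring expansion and not by a direct cyclisation. Relative to the known cases the carbonyl is more electrophilic, the strain added on closing to 21 is comparable and the fragmentation is more exergonic, which is why the sequence should go through. No stereocentre of the target is created: C2 and C3 are spectators whose trans relation is the stable one even though C2 is now enolisable, and C4 is formed as a mixture that is erased in step 15. The step needs C- over O-arylation (the strained enolate keeps its charge on carbon), ring closure faster than protonation of the aryl anion (aprotic medium in which 19 is the only acid) and survival of 19 and 22 toward fluoride (anhydrous salt, work-up at full conversion), and the regiochemistry is secured by the methoxy group.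

**Step 13**
Reactants: 23 4-bromo-2,6-dimethoxyphenol
Product: 24 2-(benzyloxy)-5-bromo-1,3-dimethoxybenzene
Conditions: BnBr, K2CO3, DMF, 60 °C
Reagents that add atoms: benzyl bromide, BrCc1ccccc1
Why: Williamson O-benzylation, as in step 1.

**Step 14**
Reactants: 22 (2R,3R)-7-(benzyloxy)-2,3-bis[(benzyloxy)methyl]-6,8-dimethoxy-4-(phenylsulfonyl)-3,4-dihydronaphthalen-1(2H)-one; 24 2-(benzyloxy)-5-bromo-1,3-dimethoxybenzene
Product: 27 (2R,3R)-7-(benzyloxy)-1-[4-(benzyloxy)-3,5-dimethoxyphenyl]-2,3-bis[(benzyloxy)methyl]-6,8-dimethoxy-4-(phenylsulfonyl)-1,2,3,4-tetrahydronaphthalen-1-ol (C1 and C4 epimers), via aryllithium 25 (not isolated), via arylcerium dichloride 26 (not isolated)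
Conditions: 24 (3 equiv), n-BuLi, THF, −78 °C; anhydrous CeCl3, −78 °C; then 22, −78 to −40 °C
Reagents that add atoms: none
Why: Bromine–lithium exchange and transmetalation give the weakly basic organocerium reagent, which adds to hindered, enolisable ketones in preference to deprotonating them (here C2–H with its β-benzyloxy group and the sulfonyl-activated C4–H); the configuration of the new carbinol centre does not matter because it is ionised in step 16.

**Step 15**
Reactants: 27 (2R,3R)-7-(benzyloxy)-1-[4-(benzyloxy)-3,5-dimethoxyphenyl]-2,3-bis[(benzyloxy)methyl]-6,8-dimethoxy-4-(phenylsulfonyl)-1,2,3,4-tetrahydronaphthalen-1-ol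
Product: 28 (2R,3R)-7-(benzyloxy)-1-[4-(benzyloxy)-3,5-dimethoxyphenyl]-2,3-bis[(benzyloxy)methyl]-6,8-dimethoxy-1,2,3,4-tetrahydronaphthalen-1-ol (C1 epimers)
Conditions: Mg turnings, MeOH, rt to 50 °C
Reagents that add atoms: none
Why: Single-electron reductive desulfonylation of the benzylic sulfone by Mg in MeOH, which removes the C4 stereocentre; it is placed after the carbonyl addition so that no ketone is exposed to the reductant, and benzyl ethers are inert.

**Step 16**
Reactants: 28 (2R,3R)-7-(benzyloxy)-1-[4-(benzyloxy)-3,5-dimethoxyphenyl]-2,3-bis[(benzyloxy)methyl]-6,8-dimethoxy-1,2,3,4-tetrahydronaphthalen-1-ol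
Product: 29 (1S,2R,3R)-7-(benzyloxy)-1-[4-(benzyloxy)-3,5-dimethoxyphenyl]-2,3-bis[(benzyloxy)methyl]-6,8-dimethoxy-1,2,3,4-tetrahydronaphthalene
Conditions: Et3SiH (5 equiv), TFA, CH2Cl2, −40 to 0 °C
Reagents that add atoms: none
Why: Ionic hydrogenation: acid ionises the doubly benzylic tertiary alcohol and Et3SiH delivers hydride to the planar C1 cation along the axial trajectory of the half-chair in which the C2 and C3 arms are pseudo-equatorial, that is anti to the axial C2–H and on the face of the C2 arm, so the aryl group ends trans to C2 and cis to C3 (1S), the trans outcome that ionic hydrogenation gives as a rule in six-membered rings. Excess silane at low temperature should capture the cation before it can lose the C2 proton.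

**Step 17**
Reactants: 29 (1S,2R,3R)-7-(benzyloxy)-1-[4-(benzyloxy)-3,5-dimethoxyphenyl]-2,3-bis[(benzyloxy)methyl]-6,8-dimethoxy-1,2,3,4-tetrahydronaphthalene
Product: 30 [(1S,2R,3R)-7-hydroxy-1-(4-hydroxy-3,5-dimethoxyphenyl)-6,8-dimethoxy-1,2,3,4-tetrahydronaphthalene-2,3-diyl]dimethanol (target)
Conditions: H2 (1 atm), Pd/C, EtOAc/EtOH, rt
Reagents that add atoms: none
Why: Hydrogenolysis of all four benzyl ethers over Pd/C in one operation; the diarylmethine C1–H and the aryl–oxygen bonds are stable under these conditions.

## Compound list

1 | syringaldehyde (4-hydroxy-3,5-dimethoxybenzaldehyde) | COc1cc(C=O)cc(OC)c1O | starting material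
2 | 4-(benzyloxy)-3,5-dimethoxybenzaldehyde | COc1cc(C=O)cc(OC)c1OCc1ccccc1 | intermediate
3 | 4-(benzyloxy)-3,5-dimethoxyphenyl formate | COc1cc(OC=O)cc(OC)c1OCc1ccccc1 | intermediate
4 | 4-(benzyloxy)-3,5-dimethoxyphenol | COc1cc(O)cc(OC)c1OCc1ccccc1 | intermediate
5 | 4-(benzyloxy)-2-bromo-3,5-dimethoxyphenol | COc1cc(O)c(Br)c(OC)c1OCc1ccccc1 | intermediate
6 | [4-(benzyloxy)-2-bromo-3,5-dimethoxyphenoxy]trimethylsilane | COc1cc(O[Si](C)(C)C)c(Br)c(OC)c1OCc1ccccc1 | intermediate
7 | [3-(benzyloxy)-2,4-dimethoxy-6-(trimethylsilyloxy)phenyl]lithium | COc1cc(O[Si](C)(C)C)c([Li])c(OC)c1OCc1ccccc1 | intermediate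
8 | lithium 4-(benzyloxy)-3,5-dimethoxy-2-(trimethylsilyl)phenoxide | [Li+].[O-]c1cc(OC)c(OCc2ccccc2)c(OC)c1[Si](C)(C)C | intermediate
9 | 4-(benzyloxy)-3,5-dimethoxy-2-(trimethylsilyl)phenyl trifluoromethanesulfonate | COc1cc(OS(=O)(=O)C(F)(F)F)c([Si](C)(C)C)c(OC)c1OCc1ccccc1 | intermediate
10 | fumaric acid | OC(=O)/C=C/C(=O)O | starting material
11 | (+)-menthol, (1S,2R,5S)-5-methyl-2-(propan-2-yl)cyclohexan-1-ol | C[C@H]1CC[C@@H]([C@H](C1)O)C(C)C | starting material
12 | di-(+)-menthyl fumarate, bis[(1S,2R,5S)-5-methyl-2-(propan-2-yl)cyclohexyl] (2E)-but-2-enedioate | C[C@H]1CC[C@@H]([C@H](C1)OC(=O)/C=C/C(=O)O[C@H]2C[C@@H](C)CC[C@@H]2C(C)C)C(C)C | intermediate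
13 | 1,1-dimethoxyethene | C=C(OC)OC | starting material
14 | di-(+)-menthyl (1R,2S)-3,3-dimethoxycyclobutane-1,2-dicarboxylate | COC1(OC)C[C@@H](C(=O)O[C@H]2C[C@@H](C)CC[C@@H]2C(C)C)[C@@H]1C(=O)O[C@H]1C[C@@H](C)CC[C@@H]1C(C)C | intermediate
15 | [(1R,2R)-3,3-dimethoxycyclobutane-1,2-diyl]dimethanol | COC1(OC)C[C@@H](CO)[C@@H]1CO | intermediate
16 | (2R,3R)-2,3-bis[(benzyloxy)methyl]-1,1-dimethoxycyclobutane | COC1(OC)C[C@@H](COCc2ccccc2)[C@@H]1COCc1ccccc1 | intermediate
17 | (2R,3R)-2,3-bis[(benzyloxy)methyl]cyclobutan-1-one | O=C1C[C@@H](COCc2ccccc2)[C@@H]1COCc1ccccc1 | intermediate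
18 | (2R,3R)-2,3-bis[(benzyloxy)methyl]-4-(phenylsulfanyl)cyclobutan-1-one (C4 epimers) | O=C1C(Sc2ccccc2)[C@@H](COCc2ccccc2)[C@@H]1COCc1ccccc1 | intermediate
19 | (2R,3R)-2,3-bis[(benzyloxy)methyl]-4-(phenylsulfonyl)cyclobutan-1-one (C4 epimers) | O=C1C(S(=O)(=O)c2ccccc2)[C@@H](COCc2ccccc2)[C@@H]1COCc1ccccc1 | intermediate
20 | 4-(benzyloxy)-3,5-dimethoxy-1,2-didehydrobenzene (aryne) | COC1=CC#CC(OC)=C1OCc1ccccc1 | intermediate
21 | cesium alkoxide of the benzocyclobutenol fused to the cyclobutane across C1–C4 (adduct of 20 and the C4 anion of 19) | [Cs+].[O-]C12c3c(OC)c(OCc4ccccc4)c(OC)cc3C1(S(=O)(=O)c1ccccc1)[C@@H](COCc1ccccc1)[C@@H]2COCc1ccccc1 | intermediate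
22 | (2R,3R)-7-(benzyloxy)-2,3-bis[(benzyloxy)methyl]-6,8-dimethoxy-4-(phenylsulfonyl)-3,4-dihydronaphthalen-1(2H)-one (C4 epimers) | O=C1c2c(cc(OC)c(OCc3ccccc3)c2OC)C(S(=O)(=O)c2ccccc2)[C@@H](COCc2ccccc2)[C@@H]1COCc1ccccc1 | intermediate
23 | 4-bromo-2,6-dimethoxyphenol | COc1cc(Br)cc(OC)c1O | starting material
24 | 2-(benzyloxy)-5-bromo-1,3-dimethoxybenzene | COc1cc(Br)cc(OC)c1OCc1ccccc1 | intermediate
25 | [4-(benzyloxy)-3,5-dimethoxyphenyl]lithium | [Li]c1cc(OC)c(OCc2ccccc2)c(OC)c1 | intermediate
26 | [4-(benzyloxy)-3,5-dimethoxyphenyl]cerium dichloride | Cl[Ce](Cl)c1cc(OC)c(OCc2ccccc2)c(OC)c1 | intermediate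
27 | (2R,3R)-7-(benzyloxy)-1-[4-(benzyloxy)-3,5-dimethoxyphenyl]-2,3-bis[(benzyloxy)methyl]-6,8-dimethoxy-4-(phenylsulfonyl)-1,2,3,4-tetrahydronaphthalen-1-ol (C1 and C4 epimers) | OC1(c2cc(OC)c(OCc3ccccc3)c(OC)c2)c2c(cc(OC)c(OCc3ccccc3)c2OC)C(S(=O)(=O)c2ccccc2)[C@@H](COCc2ccccc2)[C@@H]1COCc1ccccc1 | intermediate
28 | (2R,3R)-7-(benzyloxy)-1-[4-(benzyloxy)-3,5-dimethoxyphenyl]-2,3-bis[(benzyloxy)methyl]-6,8-dimethoxy-1,2,3,4-tetrahydronaphthalen-1-ol (C1 epimers) | OC1(c2cc(OC)c(OCc3ccccc3)c(OC)c2)c2c(cc(OC)c(OCc3ccccc3)c2OC)C[C@@H](COCc2ccccc2)[C@@H]1COCc1ccccc1 | intermediate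
29 | (1S,2R,3R)-7-(benzyloxy)-1-[4-(benzyloxy)-3,5-dimethoxyphenyl]-2,3-bis[(benzyloxy)methyl]-6,8-dimethoxy-1,2,3,4-tetrahydronaphthalene | COc1cc([C@H]2c3c(cc(OC)c(OCc4ccccc4)c3OC)C[C@@H](COCc3ccccc3)[C@@H]2COCc2ccccc2)cc(OC)c1OCc1ccccc1 | intermediate
30 | [(1S,2R,3R)-7-hydroxy-1-(4-hydroxy-3,5-dimethoxyphenyl)-6,8-dimethoxy-1,2,3,4-tetrahydronaphthalene-2,3-diyl]dimethanol, (1S,2R,3R)-lyoniresinol | COc1cc([C@H]2c3c(cc(OC)c(O)c3OC)C[C@@H](CO)[C@@H]2CO)cc(OC)c1O | target

## Step count and least certain steps

Total step count: 17. Longest linear sequence: 12 steps (steps 5 to 12, then 14 to 17). Steps 1 to 4 and step 13 make the two aryl building blocks.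

**Step 12 (key step, proposed new method).** What may go wrong: the aryl anion is protonated by unreacted 19 before it closes onto the carbonyl, so the reaction stops at simple C-arylation; the strained keto sulfone may be opened by fluoride or traces of water in a retro-Claisen sense; the product may lose benzyl alcohol by base-induced elimination at C2. Fallback (known chemistry): ring B is built classically, with C4 taken from the aldehyde carbon of 2 so that only the easy C1–C8a bond is made on the arene; it sets out from 2 and rejoins at 30. Stobbe condensation of 2 with dimethyl succinate (NaOMe, MeOH) gives the (E)-half-ester F1, and asymmetric hydrogenation (H2, [Rh(cod)2]BF4 with an enantiopure bisphosphine of the sense that gives the R acid) gives the succinic half-ester F2. Reduction of the ester of its potassium salt with Ca(BH4)2 and acid lactonisation give the β-arylmethyl lactone F3. The lithium enolate of F3 adds to a second equivalent of 2, anti to the ring substituent, to give the aldol adduct F4, and trifluoroacetic acid closes C1–C8a by Friedel–Crafts alkylation with the aryl group trans to C2, giving the aryltetralin lactone F5. LiAlH4 gives the diol F6, and hydrogenolysis over Pd/C gives 30.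

**Step 16 (ionic hydrogenation, sets C1).** What may go wrong: hydride is delivered to the other face of the cation, for example if the C2 arm turns pseudo-axial to escape the neighbouring aryl group, giving the 1,2-cis isomer; the cation may also lose the C2 proton and be reprotonated, scrambling C2. Fallback: the roles of hydrogen and aryl group are exchanged, so that whichever face the C1 cation prefers, one of the two orders gives the trans product; it sets out from 22 and rejoins at 30. NaBH4 reduces 22 to the alcohol F7, and Mg in MeOH removes the sulfone to give the secondary alcohol F8. Trifluoroacetic acid ionises F8 in the presence of 2,6-dimethoxyphenol, which is alkylated para to its hydroxyl group to give the phenol F9, and hydrogenolysis over Pd/C gives 30.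

**Step 14 (organocerium addition).** What may go wrong: deprotonation at the sulfonyl-activated C4–H or at C2 (followed by loss of benzyloxide) outruns addition to the hindered, peri-substituted carbonyl. Fallback: the acidic sulfone is removed before the carbon nucleophile is introduced; it sets out from 22 and rejoins at 28. 22 is reduced with NaBH4 to the alcohol F7 and desulfonylated with Mg in MeOH to the secondary alcohol F8, Swern oxidation of F8 gives the ketone F10, and 26 adds to F10 to give 28.

**Step 10 (sulfenylation of the cyclobutanone).** What may go wrong: the reactive cyclobutanone enolate undergoes aldol self-condensation, partial deprotonation at C2 leads to loss of benzyloxide, or the more acidic product is sulfenylated twice. Fallback: the enolate is never allowed to accumulate; it sets out from 17 and rejoins at 18. Deprotonation of 17 with LiN(iPr)2 in the presence of Me3SiCl (internal quench, THF, −78 °C) gives the silyl enol ether F11, which is sulfenylated by PhSCl in CH2Cl2 at −78 °C to give 18.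

**Step 3 (bromination).** What may go wrong: over-bromination, or oxidation of the very electron-rich para-alkoxyphenol to a quinone by the brominating agent. Fallback: the silyl group is introduced by directed ortho-metalation without a halogen; it sets out from 4 and rejoins at 9. Isopropyl isocyanate and Et3N convert 4 to the carbamate F12. In-situ N-silylation (Me3SiOTf, TMEDA), lithiation between the carbamate and methoxy groups with n-BuLi and quenching with Me3SiCl give the silyl carbamate F13. Et2NH and DBU in MeCN remove the carbamoyl group, and PhNTf2 triflates the phenoxide in the same flask to give 9.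

## Further compounds

F1 | step 12 | (E)-4-[4-(benzyloxy)-3,5-dimethoxyphenyl]-3-(methoxycarbonyl)but-3-enoic acid | COC(=O)/C(CC(=O)O)=C/c1cc(OC)c(OCc2ccccc2)c(OC)c1
F2 | step 12 | (3R)-4-[4-(benzyloxy)-3,5-dimethoxyphenyl]-3-(methoxycarbonyl)butanoic acid | COc1cc(C[C@@H](C(=O)OC)CC(=O)O)cc(OC)c1OCc1ccccc1
F3 | step 12 | (4R)-4-{[4-(benzyloxy)-3,5-dimethoxyphenyl]methyl}oxolan-2-one | COc1cc(C[C@H]2COC(=O)C2)cc(OC)c1OCc1ccccc1
F4 | step 12 | (3S,4R)-4-{[4-(benzyloxy)-3,5-dimethoxyphenyl]methyl}-3-{[4-(benzyloxy)-3,5-dimethoxyphenyl](hydroxy)methyl}oxolan-2-one (carbinol epimers) | COc1cc(C[C@H]2COC(=O)[C@@H]2C(O)c2cc(OC)c(OCc3ccccc3)c(OC)c2)cc(OC)c1OCc1ccccc1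
F5 | step 12 | lactone of (1S,2R,3R)-7-(benzyloxy)-1-[4-(benzyloxy)-3,5-dimethoxyphenyl]-3-(hydroxymethyl)-6,8-dimethoxy-1,2,3,4-tetrahydronaphthalene-2-carboxylic acid | COc1cc([C@H]2c3c(cc(OC)c(OCc5ccccc5)c3OC)C[C@H]4COC(=O)[C@H]24)cc(OC)c1OCc1ccccc1
F6 | step 12 | [(1S,2R,3R)-7-(benzyloxy)-1-[4-(benzyloxy)-3,5-dimethoxyphenyl]-6,8-dimethoxy-1,2,3,4-tetrahydronaphthalene-2,3-diyl]dimethanol | COc1cc([C@H]2c3c(cc(OC)c(OCc4ccccc4)c3OC)C[C@@H](CO)[C@@H]2CO)cc(OC)c1OCc1ccccc1
F7 | step 16 | (2R,3R)-7-(benzyloxy)-2,3-bis[(benzyloxy)methyl]-6,8-dimethoxy-4-(phenylsulfonyl)-1,2,3,4-tetrahydronaphthalen-1-ol (C1 and C4 epimers) | OC1c2c(cc(OC)c(OCc3ccccc3)c2OC)C(S(=O)(=O)c2ccccc2)[C@@H](COCc2ccccc2)[C@@H]1COCc1ccccc1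
F8 | step 16 | (2R,3R)-7-(benzyloxy)-2,3-bis[(benzyloxy)methyl]-6,8-dimethoxy-1,2,3,4-tetrahydronaphthalen-1-ol (C1 epimers) | OC1c2c(cc(OC)c(OCc3ccccc3)c2OC)C[C@@H](COCc2ccccc2)[C@@H]1COCc1ccccc1
F9 | step 16 | 4-[(1S,2R,3R)-7-(benzyloxy)-2,3-bis[(benzyloxy)methyl]-6,8-dimethoxy-1,2,3,4-tetrahydronaphthalen-1-yl]-2,6-dimethoxyphenol | COc1cc([C@H]2c3c(cc(OC)c(OCc4ccccc4)c3OC)C[C@@H](COCc3ccccc3)[C@@H]2COCc2ccccc2)cc(OC)c1O
F10 | step 14 | (2R,3R)-7-(benzyloxy)-2,3-bis[(benzyloxy)methyl]-6,8-dimethoxy-3,4-dihydronaphthalen-1(2H)-one | O=C1c2c(cc(OC)c(OCc3ccccc3)c2OC)C[C@@H](COCc2ccccc2)[C@@H]1COCc1ccccc1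
F11 | step 10 | {[(3R,4R)-3,4-bis[(benzyloxy)methyl]cyclobut-1-en-1-yl]oxy}trimethylsilane | C[Si](C)(C)OC1=C[C@@H](COCc2ccccc2)[C@@H]1COCc1ccccc1
F12 | step 3 | 4-(benzyloxy)-3,5-dimethoxyphenyl N-(propan-2-yl)carbamate | CC(C)NC(=O)Oc1cc(OC)c(OCc2ccccc2)c(OC)c1
F13 | step 3 | 4-(benzyloxy)-3,5-dimethoxy-2-(trimethylsilyl)phenyl N-(propan-2-yl)carbamate | CC(C)NC(=O)Oc1cc(OC)c(OCc2ccccc2)c(OC)c1[Si](C)(C)C
A1 | alternative 1 | cis-fused dichlorocyclobutanone on C2–C3 of the protected 1-aryltetralin, anti to the aryl group | COc1cc2C[C@@H]3C(=O)C(Cl)(Cl)[C@@H]3[C@@H](c3cc(OC)c(OCc4ccccc4)c(OC)c3)c2c(OC)c1OCc1ccccc1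
A2 | alternative 1 | 7-(benzyloxy)-1-[4-(benzyloxy)-3,5-dimethoxyphenyl]-6,8-dimethoxy-1,4-dihydronaphthalene (single C1 enantiomer) | COc1cc2CC=C[C@@H](c3cc(OC)c(OCc4ccccc4)c(OC)c3)c2c(OC)c1OCc1ccccc1
A3 | alternative 1 | dichloroketene | ClC(Cl)=C=O
A4 | alternative 2 | dimethyl all-trans-7-(benzyloxy)-1-[4-(benzyloxy)-3,5-dimethoxyphenyl]-6,8-dimethoxy-1,2,3,4-tetrahydronaphthalene-2,3-dicarboxylate | COC(=O)[C@@H]1Cc2cc(OC)c(OCc3ccccc3)c(OC)c2[C@H](c2cc(OC)c(OCc3ccccc3)c(OC)c2)[C@H]1C(=O)OC
A5 | alternative 2 | methyl 3-[4-(benzyloxy)-3,5-dimethoxyphenyl]-3-[3-(benzyloxy)-2,4-dimethoxy-6-(3-methoxy-3-oxopropyl)phenyl]propanoate (single enantiomer at C1) | COC(=O)CCc1cc(OC)c(OCc2ccccc2)c(OC)c1[C@@H](CC(=O)OC)c1cc(OC)c(OCc2ccccc2)c(OC)c1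
A6 | alternative 3 | lactone-fused 7-(benzyloxy)-6,8-dimethoxy-1-tetralone (β-keto lactone, C2 enolisable) | O=C1c2c(OC)c(OCc3ccccc3)c(OC)cc2C[C@H]2COC(=O)C12
A7 | alternative 3 | 1-[3-(benzyloxy)-2,4-dimethoxybenzoyl]-3-oxabicyclo[3.1.0]hexan-2-one (5R bridgehead, cis-fused) | O=C(c1ccc(OC)c(OCc2ccccc2)c1OC)[C@]12C[C@H]1COC2=O
A8 | alternative 3 | (R)-epichlorohydrin | ClC[C@H]1CO1
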